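**Plan**

- Retrosynthesis: first all benzyl ethers and bromine caps are removed; then the C4(unit 3)–C6(unit 4) bond is cut; then, in one cut, the O1–C8a and C4a–C4 bonds of ring C of unit 3; then the C4(unit 2)–C8(ring A of unit 3) bond; last the C4(unit 1)–C6(unit 2) bond.
- Enabling feature: ring A of unit 3 is a 1,3,5-trioxygenated benzene in which O1 and C4 sit on the neighbouring carbons C8a and C4a. This ring can therefore serve as an aryne (C4a≡C8a) polarised by the C5 oxygen, and the chain O1–C2–C3–C4 can be delivered as an alkoxide at one end and an aldehyde at the other.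
- Forward: benzylated, bromine-capped (−)-epicatechin units are made; units 1 and 2 are joined 4β→6; a silylated phloroglucinol-type arene (the future ring A of unit 3) is attached to C4 of unit 2 and converted into an ortho-silylaryl triflate.
- Ring C of unit 3 then arises by fluoride-triggered aryne annulation with an aldol-derived 3-silyloxy aldehyde; the new C4 carbinol is ionised to join unit 4 (4β→6); hydrogenolysis ends the route.
- Stereochemistry: C2/C3 of units 1, 2 and 4 come from (−)-epicatechin; C2/C3 of unit 3 from an Evans syn-glycolate aldol; the three interflavan C4 centres from attack on C4 cations trans to the C3 benzyloxy group. The 4→6 links are fixed by C8 bromine caps, the 4→8 link by the position of the aryne.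

Key step: step 17

Remark on the chemistry: units are numbered from the top (unit 1) to the bottom (unit 4). All four are (2R,3R)-epicatechin units with 3,4-trans (4β) interflavan bonds. The C4 carbinol of 28 is carried as a mixture of epimers (its SMILES leaves this centre undefined) because step 19 ionises it.

**Route**

Step 1
Reactants: 1 (−)-epicatechin
Product: 2 5,7,3',4'-tetra-O-benzyl-(−)-epicatechin
Conditions: BnBr, K2CO3, DMF, 0 °C to rt
Reagents that add atoms: benzyl bromide, BrCc1ccccc1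
Why: Williamson etherification in which the four phenols are alkylated under carbonate while the secondary 3-OH stays free and the mild base avoids epimerisation at C2.

Step 2
Reactants: 2 5,7,3',4'-tetra-O-benzyl-(−)-epicatechin
Product: 3 3,5,7,3',4'-penta-O-benzyl-(−)-epicatechin
Conditions: NaH, BnBr, DMF, 0 °C to rt
Reagents that add atoms: benzyl bromide, BrCc1ccccc1
Why: Williamson etherification of the remaining secondary alcohol through its sodium alkoxide, which removes the only O–H that could later capture the aryne and gives an ether that is cleaved with all the others at the end.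

Step 3
Reactants: 3 3,5,7,3',4'-penta-O-benzyl-(−)-epicatechin
Product: 4 4β-(2-ethoxyethoxy)-3,5,7,3',4'-penta-O-benzylepicatechin
Conditions: DDQ, 2-ethoxyethanol, CH2Cl2, rt
Reagents that add atoms: 2-ethoxyethanol, CCOCCO
Why: DDQ-mediated benzylic oxidation in which hydride abstraction at C4 gives the cation stabilised by the 5,7-dialkoxy ring A and the alcohol adds trans to the 3-benzyloxy group (4β).

Step 4
Reactants: 4 4β-(2-ethoxyethoxy)-3,5,7,3',4'-penta-O-benzylepicatechin
Product: 5 6,8-dibromo-4β-(2-ethoxyethoxy)-3,5,7,3',4'-penta-O-benzylepicatechin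
Conditions: NBS (2.2 equiv), NaHCO3, CH2Cl2, −40 °C to rt
Reagents that add atoms: N-bromosuccinimide, O=C1CCC(=O)N1Br
Why: Electrophilic aromatic bromination of both free positions of ring A (C8, then C6), so that the cation later formed from 5 finds no nucleophilic position on a second molecule of 5.

Step 5
Reactants: 4 4β-(2-ethoxyethoxy)-3,5,7,3',4'-penta-O-benzylepicatechin
Product: 6 8-bromo-4β-(2-ethoxyethoxy)-3,5,7,3',4'-penta-O-benzylepicatechin
Conditions: NBS (1.0 equiv), NaHCO3, CH2Cl2, −78 to −20 °C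
Reagents that add atoms: N-bromosuccinimide, O=C1CCC(=O)N1Br
Why: Regioselective electrophilic bromination, since C8 of a 5,7-dialkoxyflavan reacts ahead of the more hindered C6, which installs the C8 cap that directs later C–C bond formation to C6.

Step 6
Reactants: 6 8-bromo-4β-(2-ethoxyethoxy)-3,5,7,3',4'-penta-O-benzylepicatechin
Product: 7 8-bromo-4β-[(2,6-dimethylphenyl)sulfanyl]-3,5,7,3',4'-penta-O-benzylepicatechin
Conditions: 2,6-dimethylbenzenethiol, BF3·OEt2 (cat.), CH2Cl2, −78 to −20 °C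
Reagents that add atoms: 2,6-dimethylbenzenethiol, Cc1cccc(C)c1S
Why: Lewis-acid-mediated SN1 thiolysis in which the C4 ether is ionised and the thiol adds trans to the 3-benzyloxy group, giving a hindered C4 thioether that is inert to hard Lewis acids and is ionised later by a thiophile.

Step 7
Reactants: 5 6,8-dibromo-4β-(2-ethoxyethoxy)-3,5,7,3',4'-penta-O-benzylepicatechin; 7 8-bromo-4β-[(2,6-dimethylphenyl)sulfanyl]-3,5,7,3',4'-penta-O-benzylepicatechin
Product: 8 dimer thioether: 6,8-dibromo-penta-O-benzylepicatechin-(4β→6)-[8-bromo-4β-(2,6-dimethylphenylsulfanyl)-penta-O-benzylepicatechin]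
Conditions: BF3·OEt2 (cat.), 4 Å molecular sieves, CH2Cl2, −78 to −20 °C; 7 in excess
Reagents that add atoms: none
Why: Friedel–Crafts type interflavan coupling with halogen capping, in which only the C4–O bond of 5 is ionised, C6 of 7 is the sole free ring-A position, and the nucleophile enters trans to the 3-benzyloxy group, which sets the 4β centre of unit 1.

Step 8
Reactants: 9 3,5-bis(benzyloxy)phenol
Product: 10 3,5-bis(benzyloxy)phenyl N-isopropylcarbamate
Conditions: i-PrNCO, Et3N (cat.), CH2Cl2, rt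
Reagents that add atoms: isopropyl isocyanate, CC(C)N=C=O
Why: Addition of the phenol to the isocyanate gives an N-monoalkyl carbamate, a directing group for ortho-metalation that can be removed later under mild base.

Step 9
Reactants: 10 3,5-bis(benzyloxy)phenyl N-isopropylcarbamate
Product: 14 3,5-bis(benzyloxy)-2-(trimethylsilyl)phenyl N-isopropylcarbamate, via N-silyl carbamate 11 (not isolated), via aryllithium 12 (not isolated), via N-silyl C-silyl carbamate 13 (not isolated)
Conditions: TBSOTf, TMEDA, Et2O, 0 °C to rt; n-BuLi, TMEDA, −78 °C; TMSCl, −78 °C to rt; aq. NaHSO4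
Reagents that add atoms: chlorotrimethylsilane, C[Si](C)(C)Cl
Why: Directed ortho-metalation in which N-silylation masks the N–H, n-BuLi lithiates the position flanked by the carbamate and a benzyloxy group (C2 and C6 are equivalent), TMSCl gives the aryl silane and the N-silyl group is lost on acidic work-up.

Step 10
Reactants: 14 3,5-bis(benzyloxy)-2-(trimethylsilyl)phenyl N-isopropylcarbamate
Product: 15 3,5-bis(benzyloxy)-2-(trimethylsilyl)phenol
Conditions: DBU, Et2NH, MeCN, 40 °C
Reagents that add atoms: none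
Why: Base-induced E1cB cleavage of the N-monoalkyl carbamate releases the phenol and isopropyl isocyanate, which diethylamine scavenges as a urea, under conditions that leave the aryl–silicon bond intact.

Step 11
Reactants: 8 dimer thioether; 15 3,5-bis(benzyloxy)-2-(trimethylsilyl)phenol
Product: 16 dimer phenol: 6,8-dibromo-penta-O-benzylepicatechin-(4β→6)-[8-bromo-penta-O-benzylepicatechin] carrying a 2-hydroxy-4,6-bis(benzyloxy)-3-(trimethylsilyl)phenyl group at C4β of unit 2
Conditions: AgBF4, 2,6-di-tert-butyl-4-methylpyridine, THF/CH2Cl2, −20 to 0 °C; 15 in excess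
Reagents that add atoms: none
Why: Thiophile-promoted Friedel–Crafts alkylation in which monovalent silver abstracts the arylthio group, the C4 cation of unit 2 is attacked trans to the 3-benzyloxy group (4β) by C6 of the phenol, the only ring position not shielded by the silyl group or by two flanking benzyloxy groups, and the hindered pyridine takes up the acid so that the aryl–silicon bond survives.

Step 12
Reactants: 16 dimer phenol
Product: 17 dimer silyl triflate: as 16 with the phenol converted into its trifluoromethanesulfonate (ortho to the trimethylsilyl group)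
Conditions: Tf2O, pyridine, CH2Cl2, −78 to 0 °C
Reagents that add atoms: trifluoromethanesulfonic anhydride, O=S(=O)(OS(=O)(=O)C(F)(F)F)C(F)(F)F
Why: O-Sulfonylation of the hindered phenol completes the ortho-silylaryl triflate, the standard fluoride-triggered aryne precursor.

Step 13
Reactants: 18 3,4-bis(benzyloxy)benzaldehyde; 19 (S)-4-benzyl-3-(2-benzyloxyacetyl)oxazolidin-2-one
Product: 21 (S)-4-benzyl-3-[(2S,3R)-2-(benzyloxy)-3-[3,4-bis(benzyloxy)phenyl]-3-hydroxypropanoyl]oxazolidin-2-one, via boron Z-enolate 20 (not isolated)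
Conditions: Bu2BOTf, Et3N, CH2Cl2, −78 to 0 °C; then pH 7 buffer, MeOH, H2O2
Reagents that add atoms: none
Why: Evans syn-aldol reaction in which the Z-boron enolate reacts through a closed chair transition state and the (S)-benzyl auxiliary selects the enolate face, giving the syn adduct whose two centres become C2 (R) and C3 (R) of unit 3.

Step 14
Reactants: 21 syn-aldol adduct
Product: 22 (2S,3R)-2-(benzyloxy)-3-[3,4-bis(benzyloxy)phenyl]-3-hydroxy-N-methoxy-N-methylpropanamide
Conditions: MeNHOMe·HCl, AlMe3, THF, −20 to 0 °C; aq. potassium sodium tartrate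
Reagents that add atoms: N,O-dimethylhydroxylamine hydrochloride, CNOC.Cl
Why: Aluminium amide transamination of the β-hydroxy imide (Weinreb amide formation) removes the auxiliary without touching either stereocentre.

Step 15
Reactants: 22 Weinreb amide
Product: 23 (2S,3R)-2-(benzyloxy)-3-[3,4-bis(benzyloxy)phenyl]-N-methoxy-N-methyl-3-(triethylsilyloxy)propanamide
Conditions: TESCl, imidazole, DMF, 0 °C to rt
Reagents that add atoms: chlorotriethylsilane, CC[Si](CC)(CC)Cl
Why: Silylation of the benzylic alcohol gives a silyl ether that protects the aldol from retro-aldol cleavage during reduction and storage and is removed later by the same fluoride that triggers the aryne.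

Step 16
Reactants: 23 silylated Weinreb amide
Product: 24 (2S,3R)-2-(benzyloxy)-3-[3,4-bis(benzyloxy)phenyl]-3-(triethylsilyloxy)propanal
Conditions: i-Bu2AlH, THF, −78 °C; aq. potassium sodium tartrate
Reagents that add atoms: none
Why: Reduction of the Weinreb amide stops at the chelated tetrahedral intermediate and should give the aldehyde on work-up without epimerising the α-alkoxy centre.

Step 17
Reactants: 17 dimer silyl triflate; 24 (2S,3R)-2-(benzyloxy)-3-[3,4-bis(benzyloxy)phenyl]-3-(triethylsilyloxy)propanal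
Product: 28 trimer 4-ol: 6,8-dibromo-penta-O-benzylepicatechin-(4β→6)-[8-bromo-penta-O-benzylepicatechin]-(4β→8)-[4-hydroxy-3,5,7,3',4'-penta-O-benzylepicatechin] (C4 epimers of unit 3), via aryne 25 (not isolated), via cesium alkoxide 26 (not isolated), via aryl cesium 27 (not isolated)
Conditions: CsF, 18-crown-6, THF, 0 °C to rt; 24 in excess; then aq. NH4Cl
Reagents that add atoms: none
Why: Proposed new method: fluoride desilylates the triethylsilyl ether of 24 to the cesium alkoxide 26 and, by attack at the aryl silicon of 17, expels triflate to give the aryne 25 (C4a≡C8a of ring A of unit 3); the alkoxide oxygen adds to C8a and the resulting aryl anion 27 at C4a adds to the aldehyde carbon, so the O1–C8a and C4a–C4 bonds are made in one operation. The closest known reaction type is the aryne annulation of salicylaldehydes and ortho-hydroxyaryl ketones to xanthenols (oxygen addition to the aryne, then intramolecular carbonyl capture by the aryl anion), here extended to an aliphatic β-oxido aldehyde. Ring C of unit 3 is closed by intermolecular O-arylation followed by 6-exo-trig addition of the aryl anion to the C=O group, a formal [4+2] annulation. C2 and C3 are carried through unchanged from the aldol adduct (2,3-cis), and the only new stereocentre, the C4 carbinol, is under weak substrate control and is left as an epimer mixture because step 19 ionises it. The step needs addition at C8a and not at C4a, which the C5 benzyloxy group secures by distorting the aryne so that C8a is the electrophilic terminus and the negative charge develops at C4a next to the inductively stabilising oxygen; it needs ring closure ahead of protonation, which the silyl-masked nucleophile and aprotic THF secure because no O–H is present; and it needs the alkoxide to be arylated before retro-aldol cleavage or α-epimerisation, which slow release of 26 at 0 °C in the presence of the aryne should secure.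

Step 18
Reactants: 3 3,5,7,3',4'-penta-O-benzyl-(−)-epicatechin
Product: 29 8-bromo-3,5,7,3',4'-penta-O-benzyl-(−)-epicatechin
Conditions: NBS (1.0 equiv), CH2Cl2, −78 to 0 °C
Reagents that add atoms: N-bromosuccinimide, O=C1CCC(=O)N1Br
Why: Regioselective electrophilic bromination at C8, as in step 5, gives the capped bottom unit whose only nucleophilic ring-A position is C6.

Step 19
Reactants: 28 trimer 4-ol; 29 8-bromo-3,5,7,3',4'-penta-O-benzyl-(−)-epicatechin
Product: 30 protected tetramer: 6,8-dibromo-penta-O-benzylepicatechin-(4β→6)-[8-bromo-penta-O-benzylepicatechin]-(4β→8)-[penta-O-benzylepicatechin]-(4β→6)-[8-bromo-penta-O-benzylepicatechin]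
Conditions: TMSOTf (cat.), 4 Å molecular sieves, CH2Cl2, −78 to −40 °C; 29 in excess
Reagents that add atoms: none
Why: Friedel–Crafts type interflavan coupling in which the C4 carbinol of unit 3 is ionised (both epimers give the same cation) and C6 of the C8-capped 29 attacks trans to the 3-benzyloxy group, which sets the 4β centre of unit 3 and the 4→6 link.

Step 20
Reactants: 30 protected tetramer
Product: 31 epicatechin-(4β→6)-epicatechin-(4β→8)-epicatechin-(4β→6)-epicatechin (target)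
Conditions: H2 (1 atm), Pd(OH)2/C, Et3N, THF/MeOH/H2O, rt
Reagents that add atoms: none
Why: Catalytic hydrogenolysis should cleave all twenty benzyl ethers and the four aryl–bromine bonds in one operation, while Et3N neutralises HBr and so protects the acid-labile interflavan bonds.

**Compound list**

1 | (−)-epicatechin | Oc1cc(O)c2c(c1)O[C@H](c1ccc(O)c(O)c1)[C@H](O)C2 | starting material
2 | 5,7,3',4'-tetra-O-benzyl-(−)-epicatechin | c9ccccc9COc1cc(OCc9ccccc9)c2c(c1)O[C@H](c8ccc(OCc9ccccc9)c(OCc9ccccc9)c8)[C@H](O)C2 | intermediate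
3 | 3,5,7,3',4'-penta-O-benzyl-(−)-epicatechin | c9ccccc9COc1cc(OCc9ccccc9)c2c(c1)O[C@H](c8ccc(OCc9ccccc9)c(OCc9ccccc9)c8)[C@H](OCc9ccccc9)C2 | intermediate
4 | 4β-(2-ethoxyethoxy)-3,5,7,3',4'-penta-O-benzylepicatechin | c9ccccc9COc1cc(OCc9ccccc9)c2c(c1)O[C@H](c8ccc(OCc9ccccc9)c(OCc9ccccc9)c8)[C@H](OCc9ccccc9)[C@H]2OCCOCC | intermediate
5 | 6,8-dibromo-4β-(2-ethoxyethoxy)-3,5,7,3',4'-penta-O-benzylepicatechin | c9ccccc9COc1c(Br)c(OCc9ccccc9)c2c(c1Br)O[C@H](c8ccc(OCc9ccccc9)c(OCc9ccccc9)c8)[C@H](OCc9ccccc9)[C@H]2OCCOCC | intermediate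
6 | 8-bromo-4β-(2-ethoxyethoxy)-3,5,7,3',4'-penta-O-benzylepicatechin | c9ccccc9COc1cc(OCc9ccccc9)c2c(c1Br)O[C@H](c8ccc(OCc9ccccc9)c(OCc9ccccc9)c8)[C@H](OCc9ccccc9)[C@H]2OCCOCC | intermediate
7 | 8-bromo-4β-[(2,6-dimethylphenyl)sulfanyl]-3,5,7,3',4'-penta-O-benzylepicatechin | c9ccccc9COc1cc(OCc9ccccc9)c2c(c1Br)O[C@H](c8ccc(OCc9ccccc9)c(OCc9ccccc9)c8)[C@H](OCc9ccccc9)[C@H]2Sc7c(C)cccc7C | intermediate
8 | dimer thioether (unit 1 C4β→C6 unit 2; 2,6-dimethylphenylsulfanyl at C4β of unit 2) | c9ccccc9COc1c(Br)c(OCc9ccccc9)c2c(c1Br)O[C@H](c8ccc(OCc9ccccc9)c(OCc9ccccc9)c8)[C@H](OCc9ccccc9)[C@H]2c1c(OCc9ccccc9)c(Br)c2c(c1OCc9ccccc9)[C@H](Sc7c(C)cccc7C)[C@@H](OCc9ccccc9)[C@@H](c8ccc(OCc9ccccc9)c(OCc9ccccc9)c8)O2 | intermediate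
9 | 3,5-bis(benzyloxy)phenol | Oc1cc(OCc9ccccc9)cc(OCc9ccccc9)c1 | starting material
10 | 3,5-bis(benzyloxy)phenyl N-isopropylcarbamate | CC(C)NC(=O)Oc1cc(OCc9ccccc9)cc(OCc9ccccc9)c1 | intermediate
11 | 3,5-bis(benzyloxy)phenyl N-(tert-butyldimethylsilyl)-N-isopropylcarbamate | CC(C)N([Si](C)(C)C(C)(C)C)C(=O)Oc1cc(OCc9ccccc9)cc(OCc9ccccc9)c1 | intermediate (not isolated)
12 | 2-lithio derivative of 11 | CC(C)N([Si](C)(C)C(C)(C)C)C(=O)Oc1cc(OCc9ccccc9)cc(OCc9ccccc9)c1[Li] | intermediate (not isolated)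
13 | 3,5-bis(benzyloxy)-2-(trimethylsilyl)phenyl N-(tert-butyldimethylsilyl)-N-isopropylcarbamate | CC(C)N([Si](C)(C)C(C)(C)C)C(=O)Oc1cc(OCc9ccccc9)cc(OCc9ccccc9)c1[Si](C)(C)C | intermediate (not isolated)
14 | 3,5-bis(benzyloxy)-2-(trimethylsilyl)phenyl N-isopropylcarbamate | CC(C)NC(=O)Oc1cc(OCc9ccccc9)cc(OCc9ccccc9)c1[Si](C)(C)C | intermediate
15 | 3,5-bis(benzyloxy)-2-(trimethylsilyl)phenol | Oc1cc(OCc9ccccc9)cc(OCc9ccccc9)c1[Si](C)(C)C | intermediate
16 | dimer phenol (2-hydroxy-4,6-bis(benzyloxy)-3-(trimethylsilyl)phenyl at C4β of unit 2) | c9ccccc9COc1c(Br)c(OCc9ccccc9)c2c(c1Br)O[C@H](c8ccc(OCc9ccccc9)c(OCc9ccccc9)c8)[C@H](OCc9ccccc9)[C@H]2c1c(OCc9ccccc9)c(Br)c2c(c1OCc9ccccc9)[C@H](c1c(OCc9ccccc9)cc(OCc9ccccc9)c([Si](C)(C)C)c1O)[C@@H](OCc9ccccc9)[C@@H](c8ccc(OCc9ccccc9)c(OCc9ccccc9)c8)O2 | intermediate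
17 | dimer silyl triflate (4,6-bis(benzyloxy)-2-(trifluoromethylsulfonyloxy)-3-(trimethylsilyl)phenyl at C4β of unit 2) | c9ccccc9COc1c(Br)c(OCc9ccccc9)c2c(c1Br)O[C@H](c8ccc(OCc9ccccc9)c(OCc9ccccc9)c8)[C@H](OCc9ccccc9)[C@H]2c1c(OCc9ccccc9)c(Br)c2c(c1OCc9ccccc9)[C@H](c1c(OCc9ccccc9)cc(OCc9ccccc9)c([Si](C)(C)C)c1OS(=O)(=O)C(F)(F)F)[C@@H](OCc9ccccc9)[C@@H](c8ccc(OCc9ccccc9)c(OCc9ccccc9)c8)O2 | intermediate
18 | 3,4-bis(benzyloxy)benzaldehyde | O=Cc1ccc(OCc9ccccc9)c(OCc9ccccc9)c1 | starting material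
19 | (S)-4-benzyl-3-(2-benzyloxyacetyl)oxazolidin-2-one | O=C(COCc9ccccc9)N7C(=O)OC[C@@H]7Cc9ccccc9 | starting material
20 | dibutylboron Z-enolate of 19 | CCCCB(CCCC)O/C(N7C(=O)OC[C@@H]7Cc9ccccc9)=C\OCc9ccccc9 | intermediate (not isolated)
21 | (S)-4-benzyl-3-[(2S,3R)-2-(benzyloxy)-3-[3,4-bis(benzyloxy)phenyl]-3-hydroxypropanoyl]oxazolidin-2-one | O[C@H](c8ccc(OCc9ccccc9)c(OCc9ccccc9)c8)[C@H](OCc9ccccc9)C(=O)N7C(=O)OC[C@@H]7Cc9ccccc9 | intermediate
22 | (2S,3R)-2-(benzyloxy)-3-[3,4-bis(benzyloxy)phenyl]-3-hydroxy-N-methoxy-N-methylpropanamide | O[C@H](c8ccc(OCc9ccccc9)c(OCc9ccccc9)c8)[C@H](OCc9ccccc9)C(=O)N(C)OC | intermediate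
23 | (2S,3R)-2-(benzyloxy)-3-[3,4-bis(benzyloxy)phenyl]-N-methoxy-N-methyl-3-(triethylsilyloxy)propanamide | CC[Si](CC)(CC)O[C@H](c8ccc(OCc9ccccc9)c(OCc9ccccc9)c8)[C@H](OCc9ccccc9)C(=O)N(C)OC | intermediate
24 | (2S,3R)-2-(benzyloxy)-3-[3,4-bis(benzyloxy)phenyl]-3-(triethylsilyloxy)propanal | CC[Si](CC)(CC)O[C@H](c8ccc(OCc9ccccc9)c(OCc9ccccc9)c8)[C@H](OCc9ccccc9)C=O | intermediate
25 | aryne from 17 (C≡C between the former C–OTf and C–SiMe3 carbons) | c9ccccc9COc1c(Br)c(OCc9ccccc9)c2c(c1Br)O[C@H](c8ccc(OCc9ccccc9)c(OCc9ccccc9)c8)[C@H](OCc9ccccc9)[C@H]2c1c(OCc9ccccc9)c(Br)c2c(c1OCc9ccccc9)[C@H](C1=C(OCc9ccccc9)C=C(OCc9ccccc9)C#C1)[C@@H](OCc9ccccc9)[C@@H](c8ccc(OCc9ccccc9)c(OCc9ccccc9)c8)O2 | intermediate (not isolated)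
26 | cesium (1R,2S)-2-(benzyloxy)-1-[3,4-bis(benzyloxy)phenyl]-3-oxopropan-1-olate | [Cs+].[O-][C@H](c8ccc(OCc9ccccc9)c(OCc9ccccc9)c8)[C@H](OCc9ccccc9)C=O | intermediate (not isolated)
27 | aryl cesium formed by O-arylation (aryl ether at C8a, C–Cs at C4a, aldehyde still open) | c9ccccc9COc1c(Br)c(OCc9ccccc9)c2c(c1Br)O[C@H](c8ccc(OCc9ccccc9)c(OCc9ccccc9)c8)[C@H](OCc9ccccc9)[C@H]2c1c(OCc9ccccc9)c(Br)c2c(c1OCc9ccccc9)[C@H](c1c(OCc9ccccc9)cc(OCc9ccccc9)c([Cs])c1O[C@H](c8ccc(OCc9ccccc9)c(OCc9ccccc9)c8)[C@H](OCc9ccccc9)C=O)[C@@H](OCc9ccccc9)[C@@H](c8ccc(OCc9ccccc9)c(OCc9ccccc9)c8)O2 | intermediate (not isolated)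
28 | trimer 4-ol (unit 3 = 4-hydroxy-penta-O-benzylepicatechin, C4 epimers) | c9ccccc9COc1c(Br)c(OCc9ccccc9)c2c(c1Br)O[C@H](c8ccc(OCc9ccccc9)c(OCc9ccccc9)c8)[C@H](OCc9ccccc9)[C@H]2c1c(OCc9ccccc9)c(Br)c2c(c1OCc9ccccc9)[C@H](c1c(OCc9ccccc9)cc(OCc9ccccc9)c3c1O[C@H](c8ccc(OCc9ccccc9)c(OCc9ccccc9)c8)[C@H](OCc9ccccc9)C3O)[C@@H](OCc9ccccc9)[C@@H](c8ccc(OCc9ccccc9)c(OCc9ccccc9)c8)O2 | intermediate
29 | 8-bromo-3,5,7,3',4'-penta-O-benzyl-(−)-epicatechin | c9ccccc9COc1cc(OCc9ccccc9)c2c(c1Br)O[C@H](c8ccc(OCc9ccccc9)c(OCc9ccccc9)c8)[C@H](OCc9ccccc9)C2 | intermediate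
30 | protected tetramer (twenty benzyl ethers, four bromine caps) | c9ccccc9COc1c(Br)c(OCc9ccccc9)c2c(c1Br)O[C@H](c8ccc(OCc9ccccc9)c(OCc9ccccc9)c8)[C@H](OCc9ccccc9)[C@H]2c1c(OCc9ccccc9)c(Br)c2c(c1OCc9ccccc9)[C@H](c1c(OCc9ccccc9)cc(OCc9ccccc9)c3c1O[C@H](c8ccc(OCc9ccccc9)c(OCc9ccccc9)c8)[C@H](OCc9ccccc9)[C@H]3c1c(OCc9ccccc9)c(Br)c3c(c1OCc9ccccc9)C[C@@H](OCc9ccccc9)[C@@H](c8ccc(OCc9ccccc9)c(OCc9ccccc9)c8)O3)[C@@H](OCc9ccccc9)[C@@H](c8ccc(OCc9ccccc9)c(OCc9ccccc9)c8)O2 | intermediate
31 | epicatechin-(4β→6)-epicatechin-(4β→8)-epicatechin-(4β→6)-epicatechin | Oc1cc(O)c2c(c1)O[C@H](c1ccc(O)c(O)c1)[C@H](O)[C@H]2c1c(O)cc2c(c1O)[C@H](c1c(O)cc(O)c3c1O[C@H](c1ccc(O)c(O)c1)[C@H](O)[C@H]3c1c(O)cc3c(c1O)C[C@@H](O)[C@@H](c1ccc(O)c(O)c1)O3)[C@@H](O)[C@@H](c1ccc(O)c(O)c1)O2 | target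

**Step count and risks**

Total step count: 20. Longest linear sequence: 11 steps (steps 1, 2, 3, 5, 6, 7, 11, 12, 17, 19, 20).

Steps most likely to fail:

Step 17. The alkoxide may add to the wrong aryne terminus because the bulky flavanyl group next to C8a hinders approach there. The aryne may instead be captured internally by a neighbouring benzyl ether oxygen. The alkoxide may undergo retro-aldol cleavage or α-epimerisation before it is arylated, and the aryl anion may be protonated before it closes the ring. The fallback uses known chemistry and gives up the annulation. It sets out from 8 and 4. Buffered AgBF4 activation of the thioether of 8 in the presence of excess 4, whose free C8 is the preferred nucleophilic position and whose C4 ether is inert to the thiophile, should give the trimer with a 4β-(2-ethoxyethoxy) group on unit 3 F1. Catalytic TMSOTf with excess 29 then ionises that ether, and the route is rejoined at 30.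

Step 11. The cation may attack the phenol at the position between the two benzyloxy groups, substitute the silyl group at its own carbon, or be intercepted at the phenol oxygen, and the aryl–silicon bond may be lost by protodesilylation. The fallback puts the silicon in after the C–C bond is made. It sets out from 8 and 9. AgBF4 coupling with the symmetrical, silicon-free phenol 9 should give the dimer carrying a 2-hydroxy-4,6-bis(benzyloxy)phenyl group F2. Boc2O with DMAP converts it into the aryl tert-butyl carbonate F3. Directed ortho-magnesiation with (TMP)2Mg·2LiCl, which tolerates the aryl bromides, followed by TMSCl gives the ortho-silylated carbonate F4. Methanolysis with K2CO3 in MeOH returns the route to 16.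

Step 7. Attack at the crowded C6 of the thio-substituted unit may be slow. The long-lived cation may then abstract the arylthio group from the partner or eliminate to a flav-3-ene. The fallback removes sulfur from the coupling. It sets out from 5 and 29. BF3·OEt2-mediated coupling of 5 with excess 29, which has no C4 substituent, should give the C4-unsubstituted dimer F5. DDQ oxidation with 2-ethoxyethanol at the only remaining flavan CH2 group gives the dimer 4β-(2-ethoxyethoxy) ether F6. Thiolysis with 2,6-dimethylbenzenethiol and BF3·OEt2 returns the route to 8.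

**Further compounds**

F1 | step 17 | trimer with a 4β-(2-ethoxyethoxy) group on unit 3 | c9ccccc9COc1c(Br)c(OCc9ccccc9)c2c(c1Br)O[C@H](c8ccc(OCc9ccccc9)c(OCc9ccccc9)c8)[C@H](OCc9ccccc9)[C@H]2c1c(OCc9ccccc9)c(Br)c2c(c1OCc9ccccc9)[C@H](c1c(OCc9ccccc9)cc(OCc9ccccc9)c3c1O[C@H](c8ccc(OCc9ccccc9)c(OCc9ccccc9)c8)[C@H](OCc9ccccc9)[C@H]3OCCOCC)[C@@H](OCc9ccccc9)[C@@H](c8ccc(OCc9ccccc9)c(OCc9ccccc9)c8)O2
F2 | step 11 | dimer carrying a 2-hydroxy-4,6-bis(benzyloxy)phenyl group at C4β of unit 2 | c9ccccc9COc1c(Br)c(OCc9ccccc9)c2c(c1Br)O[C@H](c8ccc(OCc9ccccc9)c(OCc9ccccc9)c8)[C@H](OCc9ccccc9)[C@H]2c1c(OCc9ccccc9)c(Br)c2c(c1OCc9ccccc9)[C@H](c1c(OCc9ccccc9)cc(OCc9ccccc9)cc1O)[C@@H](OCc9ccccc9)[C@@H](c8ccc(OCc9ccccc9)c(OCc9ccccc9)c8)O2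
F3 | step 11 | aryl tert-butyl carbonate of F2 | c9ccccc9COc1c(Br)c(OCc9ccccc9)c2c(c1Br)O[C@H](c8ccc(OCc9ccccc9)c(OCc9ccccc9)c8)[C@H](OCc9ccccc9)[C@H]2c1c(OCc9ccccc9)c(Br)c2c(c1OCc9ccccc9)[C@H](c1c(OCc9ccccc9)cc(OCc9ccccc9)cc1OC(=O)OC(C)(C)C)[C@@H](OCc9ccccc9)[C@@H](c8ccc(OCc9ccccc9)c(OCc9ccccc9)c8)O2
F4 | step 11 | ortho-silylated aryl tert-butyl carbonate | c9ccccc9COc1c(Br)c(OCc9ccccc9)c2c(c1Br)O[C@H](c8ccc(OCc9ccccc9)c(OCc9ccccc9)c8)[C@H](OCc9ccccc9)[C@H]2c1c(OCc9ccccc9)c(Br)c2c(c1OCc9ccccc9)[C@H](c1c(OCc9ccccc9)cc(OCc9ccccc9)c([Si](C)(C)C)c1OC(=O)OC(C)(C)C)[C@@H](OCc9ccccc9)[C@@H](c8ccc(OCc9ccccc9)c(OCc9ccccc9)c8)O2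
F5 | step 7 | C4-unsubstituted dimer: 6,8-dibromo-penta-O-benzylepicatechin-(4β→6)-[8-bromo-penta-O-benzylepicatechin] | c9ccccc9COc1c(Br)c(OCc9ccccc9)c2c(c1Br)O[C@H](c8ccc(OCc9ccccc9)c(OCc9ccccc9)c8)[C@H](OCc9ccccc9)[C@H]2c1c(OCc9ccccc9)c(Br)c2c(c1OCc9ccccc9)C[C@@H](OCc9ccccc9)[C@@H](c8ccc(OCc9ccccc9)c(OCc9ccccc9)c8)O2
F6 | step 7 | dimer 4β-(2-ethoxyethoxy) ether (on unit 2) | c9ccccc9COc1c(Br)c(OCc9ccccc9)c2c(c1Br)O[C@H](c8ccc(OCc9ccccc9)c(OCc9ccccc9)c8)[C@H](OCc9ccccc9)[C@H]2c1c(OCc9ccccc9)c(Br)c2c(c1OCc9ccccc9)[C@H](OCCOCC)[C@@H](OCc9ccccc9)[C@@H](c8ccc(OCc9ccccc9)c(OCc9ccccc9)c8)O2
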